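**Retrosynthetic overview**

1. The strategy rests on ring A (C1–C2–C3–C4–C5–C6–C11, seven-membered), which spans the two one-carbon bridges C4 and C6 of a bicyclo[3.1.1]heptane (cyclobutane C4–C5–C6–C7; six-membered ring C5–C6–C7–C8–C9–C10) and carries O2 and O3 cis to each other and trans to O1. That is the outcome of a pinacol coupling beside an α-alkoxy centre, so C2–C3 is cut to a C2,C3-dialdehyde whose two arms stand 1,3-cis on the cyclobutane.
2. The dialdehyde comes from one ozonolysis of a tris-alkene (C2 vinyl, C3 vinyl, C8 methylene); O1 is set by Corey–Bakshi–Shibata reduction of a C1 vinyl ketone made from a C1 lactone.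
3. That lactone (C1–O–C3 tether) is formed by an intramolecular Reformatsky reaction that delivers C11 to the C6 ketone; radical deoxygenation then leaves C6–H syn, the tether holding C11 anti.
4. The bicyclo[3.1.1]heptan-6-one comes from an intramolecular vinylketene–alkene [2+2] of an acyclic dienoic acid: the E-alkene fixes C4, the C10 methyl (rhodium-catalysed conjugate addition) steers the face, and the exocyclic methylene is the masked C8 ketone. The C3 oxygen is built into the acyclic chain, because an alkoxyl radical on the cyclobutane carbon C6 would open the four-membered ring by β-scission before it could functionalise the C4 methyl of a pinane.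
5. Ring order: cyclobutane and six-membered ring together (step 6), temporary lactone (step 9, opened in step 12), ring A (step 19).

Key step: step 19

**Remarks**

- Atom labels C1–C11 are those of the target: ring A = C1, C2, C3, C4, C5, C6, C11; cyclobutane = C4, C5, C6, C7; six-membered ring = C5 to C10. On C4 and C6, syn/anti mean towards/away from the C8–C9–C10 bridge.
- Assumption: in step 3 the (S)-BINAP complex is taken to deliver the alkenyl group to the 2si face of the E-enone, as the accepted model predicts; should the sense prove opposite, (R)-BINAP is used.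
- C8 stays an exocyclic methylene while C6 is a ketone (a C6/C8 diketone across the C7 bridgehead would invite retro-Claisen opening). It is carried through the key step as a free ketone, which SmI2 in THF without HMPA reduces far more slowly than an aldehyde, so no ketal is put on or taken off.
- Compounds 11, 13 and 14 are drawn as 2E isomers; the 2Z isomers give the same ketene 15.

**Route**

Step 1
Reactants: 1 prop-2-yn-1-ol; 2 chlorotriisopropylsilane
Product: 3 triisopropyl(prop-2-yn-1-yloxy)silane
Conditions: imidazole, CH2Cl2, 0 °C to rt
Reagents that add atoms: chlorotriisopropylsilane, CC(C)[Si](Cl)(C(C)C)C(C)C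
Why: Imidazole-promoted silylation of a primary alcohol is routine, and the triisopropylsilyl ether survives the organoaluminium, aqueous base and acid chloride stages that follow.

Step 2
Reactants: 3 triisopropyl(prop-2-yn-1-yloxy)silane; 4 trimethylaluminium; 5 2-methoxy-4,4,5,5-tetramethyl-1,3,2-dioxaborolane
Product: 7 4,4,5,5-tetramethyl-2-[(1E)-2-methyl-3-(triisopropylsilyloxy)prop-1-en-1-yl]-1,3,2-dioxaborolane, via alkenyldimethylalane 6 (not isolated)
Conditions: Me3Al (2.5 equiv), Cp2ZrCl2 (0.25 equiv), CH2Cl2, 0 °C to rt; then MeOBpin (3 equiv), 0 °C to rt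
Reagents that add atoms: trimethylaluminium, C[Al](C)C; 2-methoxy-4,4,5,5-tetramethyl-1,3,2-dioxaborolane, COB1OC(C)(C)C(C)(C)O1
Why: Negishi zirconium-catalysed carboalumination adds methyl and aluminium syn across the terminal alkyne with methyl on the internal carbon, so the metal ends trans to CH2OTIPS, and alkenyl transfer from aluminium to boron with the alkoxyborane keeps that E geometry.

Step 3
Reactants: 7 alkenyl pinacol boronate; 8 (E)-pent-3-en-2-one
Product: 9 (4R,5E)-4,6-dimethyl-7-(triisopropylsilyloxy)hept-5-en-2-one
Conditions: [Rh(cod)Cl]2 (2.5 mol %), (S)-BINAP (6 mol %), KOH (aq), 1,4-dioxane, 40 °C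
Reagents that add atoms: (E)-pent-3-en-2-one, C/C=C/C(C)=O
Why: Hayashi–Miyaura asymmetric conjugate addition, in which the alkenylrhodium–BINAP complex (monovalent rhodium) inserts the E-enone on one face only, so the future C10 stereocentre should be set as R under ligand control while the alkene geometry is carried over unchanged.

Step 4
Reactants: 9 (4R,5E)-ketone; 10 triethyl phosphonoacetate
Product: 11 ethyl (2E,5R,6E)-3,5,7-trimethyl-8-(triisopropylsilyloxy)octa-2,6-dienoate
Conditions: NaH, THF, 0 °C to 60 °C
Reagents that add atoms: triethyl phosphonoacetate, CCOC(=O)CP(=O)(OCC)OCC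
Why: Horner–Wadsworth–Emmons olefination of the methyl ketone gives the β-methyl enoate, and its 2E/2Z composition is of no consequence because both isomers lead to the same vinylketene in step 6.

Step 5
Reactants: 11 dienoate; 12 lithium hydroxide
Product: 13 (2E,5R,6E)-3,5,7-trimethyl-8-(triisopropylsilyloxy)octa-2,6-dienoic acid
Conditions: LiOH, THF/MeOH/H2O, 50 °C; then 1 M HCl to pH 3
Reagents that add atoms: lithium hydroxide, [Li+].[OH-]
Why: Saponification of the hindered enoate needs only mild heating and touches neither the silyl ether nor the C5 stereocentre, which bears no acidic hydrogen.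

Step 6
Reactants: 13 dienoic acid
Product: 16 TIPS-protected 8-methylenebicyclo[3.1.1]heptan-6-one (target labels; C3 oxygen anti on C4), via acid chloride 14 (not isolated), via vinylketene 15 (not isolated)
Conditions: (COCl)2, DMF (cat.), CH2Cl2, rt, evaporate; then slow addition to Et3N, toluene, 110 °C, final 0.01 M
Reagents that add atoms: none
Why: Dehydrochlorination at the C3 methyl of 14 gives vinylketene 15, whose intramolecular ketene–alkene [2+2] cycloaddition joins the ketene carbonyl carbon to the less substituted alkene carbon (C5) and the ketene α-carbon to the fully substituted one (C4), closing the cyclobutane and the six-membered ring together; addition is suprafacial on the alkene, so the E-CH2OTIPS group ends anti and the methyl syn on C4, and the C10 methyl, which avoids the C4 methyl in the transition state (allylic 1,3-strain), should direct the ketene to the face that gives the C5 and C7 configurations of the target.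

Step 7
Reactants: 16 silyl ether
Product: 17 C3 alcohol (hydroxymethyl anti on C4; C6 ketone; C8 methylene)
Conditions: Bu4NF, AcOH, THF, 0 °C to rt
Reagents that add atoms: none
Why: Fluoride cleaves the silyl ether, and buffering with acetic acid keeps the medium from opening the strained, non-enolisable cyclobutanone.

Step 8
Reactants: 17 C3 alcohol; 18 2-bromo-2-methylpropanoyl bromide
Product: 19 C3 2-bromo-2-methylpropanoate
Conditions: pyridine, DMAP (cat.), CH2Cl2, 0 °C
Reagents that add atoms: 2-bromo-2-methylpropanoyl bromide, CC(C)(Br)C(Br)=O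
Why: Acylation of the primary neopentyl alcohol with the reactive acyl bromide installs the C11/C1 unit on a tether that can reach only the anti face of C6.

Step 9
Reactants: 19 bromoester
Product: 21 C6-hydroxy lactone (C6–C11 bond anti; C6–OH syn), via samarium enolate 20 (not isolated)
Conditions: SmI2 (2.5 equiv), THF, −78 °C to 0 °C, 0.005 M; aq. NH4Cl
Reagents that add atoms: none
Why: In this SmI2-promoted (divalent samarium) intramolecular Reformatsky reaction, reduction of the C–Br bond gives samarium enolate 20, which can reach the strained C6 carbonyl only from the anti face through a seven-membered transition state, so C11 is attached anti and the new C6 hydroxyl is syn.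

Step 10
Reactants: 21 hydroxy lactone; 22 carbon disulfide; 23 iodomethane
Product: 25 C6 O-alkyl S-methyl xanthate of 21, via potassium xanthate 24 (not isolated)
Conditions: KN(SiMe3)2, THF, −78 °C; CS2, −78 to −20 °C; MeI, 0 °C
Reagents that add atoms: carbon disulfide, S=C=S; iodomethane, CI
Why: Xanthate formation through the alkoxide and the small electrophile CS2 is the standard entry to Barton–McCombie deoxygenation of hindered tertiary alcohols, and Chugaev elimination is impossible here because the only β-hydrogens sit at bridgeheads.

Step 11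
Reactants: 25 xanthate
Product: 26 lactone with C6–H syn (ring: C6–C11–C1(=O)–O–C3–C4)
Conditions: Bu3SnH, AIBN (cat.), toluene, 90 °C
Reagents that add atoms: none
Why: In this Barton–McCombie deoxygenation the tertiary C6 radical is held in the lactone with C11 locked anti, so hydrogen from Bu3SnH can arrive only on the syn face, which gives the C6 configuration of the target.

Step 12
Reactants: 26 lactone; 27 N,O-dimethylhydroxylamine hydrochloride
Product: 28 C3 hydroxy C1 Weinreb amide
Conditions: Me3Al, CH2Cl2, 0 °C to 40 °C; aq. KNaC4H4O6
Reagents that add atoms: N,O-dimethylhydroxylamine hydrochloride, CNOC.Cl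
Why: Weinreb aminolysis with the aluminium amide formed from Me3Al opens even α,α-disubstituted lactones, turning the lactone carbonyl (C1) into a ketone precursor and freeing the C3 alcohol.

Step 13
Reactants: 28 hydroxy amide
Product: 29 C3 aldehyde C1 Weinreb amide
Conditions: Dess–Martin periodinane, NaHCO3, CH2Cl2, rt
Reagents that add atoms: none
Why: Dess–Martin oxidation of the neopentyl primary alcohol gives a non-enolisable aldehyde under buffered conditions that leave the Weinreb amide and the alkene untouched.

Step 14
Reactants: 29 aldehyde; 30 methyltriphenylphosphonium bromide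
Product: 31 C3 vinyl C1 Weinreb amide
Conditions: KN(SiMe3)2, THF, 0 °C; then 29, −78 to 0 °C
Reagents that add atoms: methyltriphenylphosphonium bromide, C[P+](c1ccccc1)(c1ccccc1)c1ccccc1.[Br-]
Why: Wittig methylenation is far faster at the aldehyde than at the Weinreb amide and stores C3 as a vinyl group that is inert to the Grignard, borane and alkylation steps ahead.

Step 15
Reactants: 31 Weinreb amide; 32 vinylmagnesium bromide
Product: 33 C1 vinyl ketone
Conditions: THF, 0 °C to rt; inverse quench into cold 1 M HCl
Reagents that add atoms: vinylmagnesium bromide, C=C[Mg]Br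
Why: The Grignard reagent adds only once to the Weinreb amide because the magnesium chelate holds until the acidic quench, which gives the vinyl ketone and brings in C2.

Step 16
Reactants: 33 vinyl ketone
Product: 34 (1R)-allylic alcohol
Conditions: (S)-1-methyl-3,3-diphenyltetrahydro-1H,3H-pyrrolo[1,2-c][1,3,2]oxazaborole [(S)-Me-CBS, 0.5 equiv], catecholborane, toluene, −78 °C
Reagents that add atoms: none
Why: In this Corey–Bakshi–Shibata reduction under catalyst control, with the quaternary C11 as the large and vinyl as the small substituent, the (S)-catalyst should deliver hydride to the face that gives the (1R)-alcohol, and catecholborane at −78 °C does not hydroborate the three alkenes.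

Step 17
Reactants: 34 allylic alcohol; 35 4-methoxybenzyl chloride
Product: 36 O1 4-methoxybenzyl ether (tris-alkene)
Conditions: NaH, Bu4NI (cat.), DMF, 0 °C to rt
Reagents that add atoms: 4-methoxybenzyl chloride, COc1ccc(CCl)cc1
Why: Williamson etherification of the sodium alkoxide with the benzylic chloride under iodide catalysis protects O1 as an ether that tolerates SmI2 and is later removed oxidatively.

Step 18
Reactants: 36 tris-alkene; 37 ozone
Product: 39 keto-dialdehyde (C2 and C3 formyl groups; C8 ketone; O1 PMB ether), via tris-ozonide 38 (not isolated)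
Conditions: O3, CH2Cl2, −78 °C (Sudan Red 7B end point); then PPh3, −78 °C to rt; used at once
Reagents that add atoms: ozone, [O-][O+]=O
Why: Ozonolysis cleaves the three terminal alkenes in one operation, and reduction of tris-ozonide 38 with PPh3 releases the C2 and C3 aldehydes and the C8 ketone without acid or base, so the C1 stereocentre beside the new aldehyde is not disturbed and the indicator guards the anisyl ring against over-oxidation.

Step 19
Reactants: 39 keto-dialdehyde
Product: 40 tricyclic C2,C3-cis-diol (O1 PMB ether; C8 ketone)
Conditions: SmI2 (3 equiv), THF, −78 °C to rt, 0.01 M; aq. NaHCO3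
Reagents that add atoms: none
Why: SmI2 (divalent samarium) transfers one electron to each aldehyde; the first ketyl adds to the second samarium-bound carbonyl (or the two ketyls combine), forming C2–C3 and leaving a samarium diolate, and the closest known reaction type is the SmI2-mediated intramolecular pinacol coupling of α-alkoxy dialdehydes to cyclic cis-1,2-diols, as used for cyclitols. Ring A closes as a seven-membered ring by C2–C3 bond formation between two arms that the cyclobutane holds 1,3-cis and close in space on its face away from the C8–C10 bridge, so much of the entropic cost of a seven-membered closure is paid in advance. C2 and C3 are set together: both oxygens are bound to trivalent samarium in the bond-forming arrangement, which gives the cis-diol, and the C1 stereocentre from step 16 controls the face, the developing C2–O bond turning away from the C1–OPMB bond (opposed dipoles) to give the 1,2-trans-2,3-cis array. The step needs chemoselectivity for the two aldehydes over the C8 ketone, which the much slower reduction of dialkyl ketones by SmI2 in THF and the distance of C8 from both ketyls should secure. It also needs coupling to outrun protonation of the ketyls and loss of the C1 alkoxide: no proton source is added, the C3 aldehyde cannot enolise (quaternary C4), and α-alkoxy aldehydes are known to survive these conditions.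

Step 20
Reactants: 40 diol; 41 acetic anhydride
Product: 42 O2 monoacetate
Conditions: Ac2O (1.1 equiv), pyridine, CH2Cl2, −20 to 0 °C
Reagents that add atoms: acetic anhydride, CC(=O)OC(C)=O
Why: The C2 hydroxyl lies between two secondary carbons and is acylated faster than the C3 hydroxyl next to the quaternary C4, so one equivalent of anhydride at low temperature should give the 2-monoacetate.

Step 21
Reactants: 42 monoacetate; 43 angelic acid [(Z)-2-methylbut-2-enoic acid]
Product: 44 O2 acetate O3 angelate (O1 PMB ether)
Conditions: 2,4,6-trichlorobenzoyl chloride, Et3N, toluene, rt; then 42, 80 °C (no DMAP)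
Reagents that add atoms: angelic acid, C/C=C(/C)C(=O)O
Why: Yamaguchi esterification through the mixed 2,4,6-trichlorobenzoic anhydride acylates hindered secondary alcohols, and leaving out DMAP avoids the conjugate-addition pathway that isomerises angelates to tiglates.

Step 22
Reactants: 44 PMB ether
Product: 45 O1 alcohol (O2 acetate; O3 angelate)
Conditions: DDQ, CH2Cl2/pH 7 buffer, 0 °C to rt
Reagents that add atoms: none
Why: DDQ oxidises the electron-rich benzyl ether to an oxocarbenium ion that water hydrolyses, a neutral deprotection that spares the esters, the angelate alkene and the ketone.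

Step 23
Reactants: 45 O1 alcohol; 43 angelic acid
Product: 46 target (CNP0197834.1)
Conditions: 2,4,6-trichlorobenzoyl chloride, Et3N, toluene, rt; then 45, 80 °C (no DMAP)
Reagents that add atoms: angelic acid, C/C=C(/C)C(=O)O
Why: The same mixed-anhydride angeloylation on the last free hydroxyl, again without DMAP so that the Z geometry is kept, completes the target.

**Compound list**

1 | prop-2-yn-1-ol | C#CCO | starting material
2 | chlorotriisopropylsilane | CC(C)[Si](Cl)(C(C)C)C(C)C | starting material
3 | triisopropyl(prop-2-yn-1-yloxy)silane | C#CCO[Si](C(C)C)(C(C)C)C(C)C | intermediate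
4 | trimethylaluminium | C[Al](C)C | starting material
5 | 2-methoxy-4,4,5,5-tetramethyl-1,3,2-dioxaborolane | COB1OC(C)(C)C(C)(C)O1 | starting material
6 | dimethyl[(1E)-2-methyl-3-(triisopropylsilyloxy)prop-1-en-1-yl]aluminium | C[Al](C)/C=C(\C)CO[Si](C(C)C)(C(C)C)C(C)C | intermediate (not isolated)
7 | 4,4,5,5-tetramethyl-2-[(1E)-2-methyl-3-(triisopropylsilyloxy)prop-1-en-1-yl]-1,3,2-dioxaborolane | CC1(C)OB(/C=C(\C)CO[Si](C(C)C)(C(C)C)C(C)C)OC1(C)C | intermediate
8 | (E)-pent-3-en-2-one | C/C=C/C(C)=O | starting material
9 | (4R,5E)-4,6-dimethyl-7-(triisopropylsilyloxy)hept-5-en-2-one | CC(=O)C[C@@H](C)/C=C(\C)CO[Si](C(C)C)(C(C)C)C(C)C | intermediate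
10 | triethyl phosphonoacetate | CCOC(=O)CP(=O)(OCC)OCC | starting material
11 | ethyl (2E,5R,6E)-3,5,7-trimethyl-8-(triisopropylsilyloxy)octa-2,6-dienoate | CCOC(=O)/C=C(\C)C[C@@H](C)/C=C(\C)CO[Si](C(C)C)(C(C)C)C(C)C | intermediate
12 | lithium hydroxide | [Li+].[OH-] | starting material
13 | (2E,5R,6E)-3,5,7-trimethyl-8-(triisopropylsilyloxy)octa-2,6-dienoic acid | OC(=O)/C=C(\C)C[C@@H](C)/C=C(\C)CO[Si](C(C)C)(C(C)C)C(C)C | intermediate
14 | (2E,5R,6E)-3,5,7-trimethyl-8-(triisopropylsilyloxy)octa-2,6-dienoyl chloride | ClC(=O)/C=C(\C)C[C@@H](C)/C=C(\C)CO[Si](C(C)C)(C(C)C)C(C)C | intermediate (not isolated)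
15 | (5R,6E)-5,7-dimethyl-3-methylidene-8-(triisopropylsilyloxy)octa-1,6-dien-1-one (vinylketene) | O=C=CC(=C)C[C@@H](C)/C=C(\C)CO[Si](C(C)C)(C(C)C)C(C)C | intermediate (not isolated)
16 | bicyclo[3.1.1]heptan-6-one, target labels: C6 ketone; C8 exocyclic methylene; (10R)-methyl on the C6 side; C4 with methyl syn and CH2OTIPS (C3) anti; C5-H and C7-H as in the target | CC(C)[Si](OC[C@]2(C)[C@@H]3C(=O)[C@H]2C(=C)C[C@H]3C)(C(C)C)C(C)C | intermediate
17 | C3 alcohol of 16 (hydroxymethyl anti on C4) | OC[C@]2(C)[C@@H]3C(=O)[C@H]2C(=C)C[C@H]3C | intermediate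
18 | 2-bromo-2-methylpropanoyl bromide | CC(C)(Br)C(Br)=O | starting material
19 | C3 2-bromo-2-methylpropanoate of 17 | CC(C)(Br)C(=O)OC[C@]2(C)[C@@H]3C(=O)[C@H]2C(=C)C[C@H]3C | intermediate
20 | samarium enolate of the C3 isobutyrate (O-SmI2 ketene acetal) | CC(C)=C(O[Sm](I)I)OC[C@]2(C)[C@@H]3C(=O)[C@H]2C(=C)C[C@H]3C | intermediate (not isolated)
21 | hydroxy lactone: seven-membered lactone C6–C11(Me2)–C1(=O)–O–C3–C4 on the anti face; C6–OH syn; C8 methylene | O=C1OC[C@]2(C)[C@@H]3[C@@](O)([C@H]2C(=C)C[C@H]3C)C1(C)C | intermediate
22 | carbon disulfide | S=C=S | starting material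
23 | iodomethane | CI | starting material
24 | potassium O-alkyl xanthate of 21 (at C6–O) | O=C1OC[C@]2(C)[C@@H]3[C@@](OC(=S)[S-])([C@H]2C(=C)C[C@H]3C)C1(C)C.[K+] | intermediate (not isolated)
25 | O-alkyl S-methyl xanthate of 21 (at C6–O) | O=C1OC[C@]2(C)[C@@H]3[C@@](OC(=S)SC)([C@H]2C(=C)C[C@H]3C)C1(C)C | intermediate
26 | deoxygenated lactone: C6–H syn, C11 anti; C8 methylene | O=C1OC[C@]2(C)[C@@H]3[C@@H]([C@H]2C(=C)C[C@H]3C)C1(C)C | intermediate
27 | N,O-dimethylhydroxylamine hydrochloride | CNOC.Cl | starting material
28 | C3 hydroxymethyl (anti on C4), C6 (anti) C(CH3)2–C(=O)N(OMe)Me; C8 methylene | OC[C@]2(C)[C@@H]3[C@@H]([C@H]2C(=C)C[C@H]3C)C(C)(C)C(=O)N(C)OC | intermediate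
29 | C3 aldehyde analogue of 28 | O=C[C@]2(C)[C@@H]3[C@@H]([C@H]2C(=C)C[C@H]3C)C(C)(C)C(=O)N(C)OC | intermediate
30 | methyltriphenylphosphonium bromide | C[P+](c1ccccc1)(c1ccccc1)c1ccccc1.[Br-] | starting material
31 | C3 vinyl Weinreb amide | C=C[C@]2(C)[C@@H]3[C@@H]([C@H]2C(=C)C[C@H]3C)C(C)(C)C(=O)N(C)OC | intermediate
32 | vinylmagnesium bromide | C=C[Mg]Br | starting material
33 | C1 vinyl ketone (C3 vinyl; C8 methylene) | C=C[C@]2(C)[C@@H]3[C@@H]([C@H]2C(=C)C[C@H]3C)C(C)(C)C(=O)C=C | intermediate
34 | (1R)-allylic alcohol (C3 vinyl; C8 methylene) | C=C[C@]2(C)[C@@H]3[C@@H]([C@H]2C(=C)C[C@H]3C)C(C)(C)[C@H](O)C=C | intermediate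
35 | 4-methoxybenzyl chloride | COc1ccc(CCl)cc1 | starting material
36 | O1 4-methoxybenzyl ether of 34 (tris-alkene) | C=C[C@]2(C)[C@@H]3[C@@H]([C@H]2C(=C)C[C@H]3C)C(C)(C)[C@H](OCc4ccc(OC)cc4)C=C | intermediate
37 | ozone | [O-][O+]=O | starting material
38 | tris(1,2,4-trioxolane) of 36 (at C3, C2 and spiro at C8; mixture at the trioxolane carbons) | O1COOC1[C@]2(C)[C@@H]3[C@@H]([C@H]2C5(OCOO5)C[C@H]3C)C(C)(C)[C@H](OCc6ccc(OC)cc6)C7OCOO7 | intermediate (not isolated)
39 | keto-dialdehyde: C3 formyl anti on C4; C6 (anti) C(CH3)2–CH(OPMB)–CHO; C8 ketone | O=C[C@]2(C)[C@@H]3[C@@H]([C@H]2C(=O)C[C@H]3C)C(C)(C)[C@H](OCc4ccc(OC)cc4)C=O | intermediate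
40 | tricyclic diol: O2–H and O3–H cis, both trans to O1–PMB; C8 ketone | COc4ccc(CO[C@@H]1[C@@H](O)[C@@H](O)[C@]2(C)[C@@H]3[C@@H]([C@H]2C(=O)C[C@H]3C)C1(C)C)cc4 | intermediate
41 | acetic anhydride | CC(=O)OC(C)=O | starting material
42 | O2 acetate of 40 | COc4ccc(CO[C@@H]1[C@@H](OC(C)=O)[C@@H](O)[C@]2(C)[C@@H]3[C@@H]([C@H]2C(=O)C[C@H]3C)C1(C)C)cc4 | intermediate
43 | angelic acid, (Z)-2-methylbut-2-enoic acid | C/C=C(/C)C(=O)O | starting material
44 | O2 acetate O3 angelate, O1 PMB ether | COc4ccc(CO[C@@H]1[C@@H](OC(C)=O)[C@@H](OC(=O)/C(C)=C\C)[C@]2(C)[C@@H]3[C@@H]([C@H]2C(=O)C[C@H]3C)C1(C)C)cc4 | intermediate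
45 | O1 alcohol, O2 acetate, O3 angelate | O[C@@H]1[C@@H](OC(C)=O)[C@@H](OC(=O)/C(C)=C\C)[C@]2(C)[C@@H]3[C@@H]([C@H]2C(=O)C[C@H]3C)C1(C)C | intermediate
46 | CNP0197834.1 (O1 and O3 angelates, O2 acetate, C8 ketone) | C/C=C(/C)C(=O)O[C@@H]1[C@@H](OC(C)=O)[C@@H](OC(=O)/C(C)=C\C)[C@]2(C)[C@@H]3[C@@H]([C@H]2C(=O)C[C@H]3C)C1(C)C | target

**Step count and risks**

Total step count: 23. Longest linear sequence: 23 steps, from prop-2-yn-1-ol 1; every other partner is a commercial reagent.

Steps most likely to fail:

1. Step 19 (pinacol closure of ring A). The ketyls may be reduced further and protonated to the open diol, the C2 ketyl may expel the C1 alkoxide, or the two carbonyls may combine in another mutual orientation, giving the diol cis to O1 or a trans-diol. The fallback replaces reductive coupling by alkene metathesis and dihydroxylation. Setting out from 39, both aldehydes are methylenated (Ph3P=CH2, 2.2 equiv, THF, −78 to 0 °C; the hindered C8 ketone reacts far more slowly) to give the diene ketone F1. Ring-closing metathesis (second-generation Grubbs catalyst, RuCl2(=CHPh)(PCy3)(H2IMes), CH2Cl2, 40 °C) closes ring A as the C2=C3 cycloheptene F2. Dihydroxylation with OsO4 (cat.) and N-methylmorpholine N-oxide adds both oxygens to one face, normally the face opposite an allylic alkoxy group, and returns to the route at diol 40.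

2. Step 6 (vinylketene [2+2]). The vinylketene may dimerise, or be shuttled by amine hydrochloride into isomeric dienoyl species, faster than it cyclises onto the inductively deactivated allylic-ether alkene; it may also add with poor facial discrimination. The fallback makes the same ketene without base by a retro-ene reaction. From ketone 9, kinetic enolisation (LiN(i-Pr)2, THF, −78 °C) and N-(5-chloropyridin-2-yl)triflimide give the enol triflate F3. Negishi coupling with (tert-butoxyethynyl)zinc chloride (from tert-butoxyethyne, n-BuLi, ZnCl2; Pd(PPh3)4, zerovalent palladium, THF) gives the enynyl tert-butyl ether F4. Heating F4 in toluene at 80–100 °C at high dilution releases 2-methylpropene and generates vinylketene 15 under neutral conditions; 15 cyclises to 16, where the route is rejoined.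

3. Step 10 (xanthate on the C6 alcohol). The tertiary alkoxide is shielded by C11, the two bridgeheads and the C10 methyl, so it may fail to add to CS2, or it may revert by retro-aldol cleavage. The fallback is a reductive radical alkylation of the ketone, so that no C6 oxygen has to be removed. From bromoester 19, condensation of the C6 ketone with 1-amino-2-phenylaziridine gives the N-aziridinylimine F5. Slow addition of Bu3SnH with AIBN in benzene at 80 °C generates the C11 radical, which adds to the imine carbon from the anti face. The aminyl radical then loses styrene and N2, and the resulting C6 radical takes hydrogen on the syn face, giving lactone 26 directly; steps 9 to 11 are bypassed and the route is rejoined at 26.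

**Further compounds**

F1 | step 19 | diene ketone: C2 and C3 vinyl groups, O1 PMB ether, C8 ketone | C=C[C@]2(C)[C@@H]3[C@@H]([C@H]2C(=O)C[C@H]3C)C(C)(C)[C@H](OCc4ccc(OC)cc4)C=C
F2 | step 19 | ring A cycloheptene (C2=C3), O1 PMB ether, C8 ketone | COc4ccc(CO[C@@H]1C=C[C@]2(C)[C@@H]3[C@@H]([C@H]2C(=O)C[C@H]3C)C1(C)C)cc4
F3 | step 6 | (4R,5E)-4,6-dimethyl-7-(triisopropylsilyloxy)hepta-1,5-dien-2-yl trifluoromethanesulfonate | C=C(OS(=O)(=O)C(F)(F)F)C[C@@H](C)/C=C(\C)CO[Si](C(C)C)(C(C)C)C(C)C
F4 | step 6 | (5R,6E)-1-tert-butoxy-5,7-dimethyl-3-methylidene-8-(triisopropylsilyloxy)oct-6-en-1-yne | CC(C)(C)OC#CC(=C)C[C@@H](C)/C=C(\C)CO[Si](C(C)C)(C(C)C)C(C)C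
F5 | step 10 | C6 N-(2-phenylaziridin-1-yl)imine of bromoester 19 | CC(C)(Br)C(=O)OC[C@]2(C)[C@@H]3C(=NN4CC4c5ccccc5)[C@H]2C(=C)C[C@H]3C
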